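**Assumptions.** The target has no stereocentres, so no enantiocontrol is needed. In step 7 I assume the pinacol boronate exchanges or hydrolyses in situ to the boronic acid.

**Retrosynthetic overview**
1. Disconnect the benzofuran C2–aryl bond as a radical C–H arylation: a 3,5-dioxygenated aryl radical (from its boronate) adds to a 6-protected benzofuran.
2. Both aromatic cores come from resorcinol. The benzofuran is built by acetal cyclisation. The central ring is C5-borylated by Ir catalysis, with a temporary Br block on the carbon that must remain H.
3. Ring order: furan ring (step 5), then the biaryl bond (step 7), then the pyran ring by prenal annulation (step 9). The prenyl group and debromination follow.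

**Step 1**
Reactants: 1 resorcinol
Product: 2 1,3-bis(methoxymethoxy)benzene
Conditions: MOMCl, i-Pr2NEt, CH2Cl2, 0 °C → rt
Reagents that add atoms: chloromethyl methyl ether, ClCOC
Why: Bis-MOM protection makes the ring a good substrate for directed metalation and Ir borylation. No stereocentre is formed.

**Step 2**
Reactants: 2
Product: 3 2-bromo-1,3-bis(methoxymethoxy)benzene
Conditions: n-BuLi, THF, 0 °C; then BrCCl2CCl2Br, –78 °C → rt
Reagents that add atoms: 1,2-dibromotetrachloroethane, BrC(Cl)(Cl)C(Cl)(Cl)Br
Why: Directed ortho-metalation occurs between the two OMOM groups, and the aryllithium is brominated. The Br blocks the position that must stay H, because free 5-aryl-resorcinols otherwise react there with enals (as in olivetol → cannabichromene).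

**Step 3**
Reactants: 3
Product: 4 2-[4-bromo-3,5-bis(methoxymethoxy)phenyl]-4,4,5,5-tetramethyl-1,3,2-dioxaborolane
Conditions: B2pin2, [Ir(OMe)(cod)]2, dtbpy, THF, 80 °C
Reagents that add atoms: bis(pinacolato)diboron, CC1(C)OB(OC1(C)C)B1OC(C)(C)C(C)(C)O1
Why: Sterically controlled Ir C–H borylation reaches only C5, the position meta to both oxygens, which electrophilic chemistry cannot reach.

**Step 4**
Reactants: 1 resorcinol (3 equiv); 5 chloroacetaldehyde dimethyl acetal
Product: 6 1-(2,2-dimethoxyethoxy)-3-hydroxybenzene
Conditions: K2CO3, KI (cat.), DMF, 100 °C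
Reagents that add atoms: none (5 is a numbered reactant)
Why: Williamson mono-O-alkylation, with excess diol favouring the mono-ether. This supplies the C2–C3 unit of the benzofuran.

**Step 5**
Reactants: 6
Product: 7 benzofuran-6-ol
Conditions: PPA, PhCl, 100 °C
Reagents that add atoms: none
Why: Acid-promoted acetal cyclodehydration (Friedel–Crafts type). Ring closure occurs para to the free OH, which is less hindered and more activated than the position between the oxygens, giving 6-OH over 4-OH. The minor 4-OH isomer is removed by chromatography.

**Step 6**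
Reactants: 7
Product: 8 benzofuran-6-yl pivalate
Conditions: PivCl, Et3N, DMAP, CH2Cl2, 0 °C
Reagents that add atoms: pivaloyl chloride, CC(C)(C)C(Cl)=O
Why: The base-stable, acid-stable pivalate keeps the benzofuran ring inert in the later annulation steps and in the radical step. It is orthogonal to MOM.

**Step 7 (key radical step)**
Reactants: 4 (1 equiv); 8 (2 equiv)
Product: 9 2-[4-bromo-3,5-bis(methoxymethoxy)phenyl]benzofuran-6-yl pivalate
Conditions: Mn(OAc)3·2H2O (3 equiv), AcOH/MeCN (1:4), 60 °C
Reagents that add atoms: none
Why: Proposed new method: Mn(III) oxidises the boronate (exchanged to the boronic acid in wet AcOH) to the aryl radical. The radical adds to benzofuran C2, giving the benzylic C3 radical. Mn(III) oxidation and loss of H⁺ then rearomatise the ring. The closest known reaction is Mn(III)- or Ag-mediated homolytic arylation of furans, thiophenes and benzofurans with arylboronic acids. The radical is not ortho-substituted, which avoids the hindered biaryl problem of a cross-coupling; the ortho positions are functionalised afterwards. No stereocentre is formed.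

**Step 8**
Reactants: 9
Product: 10 2-(4-bromo-3,5-dihydroxyphenyl)benzofuran-6-yl pivalate
Conditions: 3 M HCl, THF/MeOH (1:1), 50 °C
Reagents that add atoms: none
Why: MOM acetals are hydrolysed by acid, while the aryl pivalate, aryl bromide and benzofuran survive. The product is a symmetric bis-phenol with C4 blocked.

**Step 9**
Reactants: 10; 11 3-methylbut-2-enal (prenal)
Product: 12 2-(chromenyl)benzofuran-6-yl pivalate, i.e. 2-[8-bromo-7-hydroxy-2,2-dimethyl-2H-chromen-5-yl]benzofuran-6-yl pivalate
Conditions: pyridine, 115 °C, sealed tube (1.1 equiv prenal)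
Reagents that add atoms: none (11 is a numbered reactant)
Why: Ortho-condensation of the phenol with the enal followed by oxa-6π electrocyclisation (the standard 2,2-dimethylchromene synthesis). With C4 blocked, the reaction can only occur at the carbon next to the aryl group. The two OH groups are equivalent by symmetry, so there is only one regio-outcome. No stereocentre is formed.

**Step 10**
Reactants: 12; 13 prenyl bromide (3-methylbut-2-enyl bromide)
Product: 14 prenylated bromochromene pivalate, i.e. 2-[8-bromo-7-hydroxy-2,2-dimethyl-6-(3-methylbut-2-enyl)-2H-chromen-5-yl]benzofuran-6-yl pivalate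
Conditions: KOH (1.0 equiv), MeOH/H2O (9:1), 0 °C → rt
Reagents that add atoms: none (13 is a numbered reactant)
Why: Phenoxide C-alkylation in a protic solvent (SN2 at the primary allylic bromide). The only free ortho carbon is the one next to the aryl group, because the other ortho position carries Br.

**Step 11**
Reactants: 14
Product: 15 2-(7-hydroxy-2,2-dimethyl-6-prenyl-2H-chromen-5-yl)benzofuran-6-yl pivalate
Conditions: (Me3Si)3SiH, AIBN, PhMe, 90 °C
Reagents that add atoms: tris(trimethylsilyl)silane, supplies H only, C[Si](C)(C)[SiH]([Si](C)(C)C)[Si](C)(C)C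
Why: Radical hydrodehalogenation removes the blocking Br without reducing the prenyl or chromene alkenes, which catalytic hydrogenolysis would reduce.

**Step 12**
Reactants: 15
Product: 16 Cathafuran C
Conditions: NaOMe (5 equiv), MeOH/THF (1:1), 60 °C; NH4Cl work-up
Reagents that add atoms: none
Why: Transesterification cleaves the pivalate to give the free 6-OH. The last product matches the target; the target is achiral.

**Compound list**
1 | resorcinol | Oc1cccc(O)c1 | starting material
2 | 1,3-bis(methoxymethoxy)benzene | COCOc1cccc(OCOC)c1 | intermediate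
3 | 2-bromo-1,3-bis(methoxymethoxy)benzene | COCOc1cccc(OCOC)c1Br | intermediate
4 | 4-bromo-3,5-bis(MOM-oxy)phenyl-Bpin | COCOc1cc(B2OC(C)(C)C(C)(C)O2)cc(OCOC)c1Br | intermediate
5 | chloroacetaldehyde dimethyl acetal | COC(OC)CCl | starting material
6 | 1-(2,2-dimethoxyethoxy)-3-hydroxybenzene | COC(OC)COc1cccc(O)c1 | intermediate
7 | benzofuran-6-ol | Oc1ccc2ccoc2c1 | intermediate
8 | benzofuran-6-yl pivalate | CC(C)(C)C(=O)Oc1ccc2ccoc2c1 | intermediate
9 | 2-[4-bromo-3,5-bis(MOM-oxy)phenyl]benzofuran-6-yl pivalate | CC(C)(C)C(=O)Oc1ccc2cc(oc2c1)-c1cc(OCOC)c(Br)c(OCOC)c1 | intermediate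
10 | 2-(4-bromo-3,5-dihydroxyphenyl)benzofuran-6-yl pivalate | CC(C)(C)C(=O)Oc1ccc2cc(oc2c1)-c1cc(O)c(Br)c(O)c1 | intermediate
11 | 3-methylbut-2-enal | CC(C)=CC=O | starting material
12 | 2-(8-bromo-7-hydroxy-2,2-dimethyl-2H-chromen-5-yl)benzofuran-6-yl pivalate | CC(C)(C)C(=O)Oc1ccc2cc(oc2c1)-c1cc(O)c(Br)c2OC(C)(C)C=Cc12 | intermediate
13 | prenyl bromide | CC(C)=CCBr | starting material
14 | 2-(8-bromo-7-hydroxy-2,2-dimethyl-6-prenyl-2H-chromen-5-yl)benzofuran-6-yl pivalate | CC(C)(C)C(=O)Oc1ccc2cc(oc2c1)-c1c(CC=C(C)C)c(O)c(Br)c2OC(C)(C)C=Cc12 | intermediate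
15 | 2-(7-hydroxy-2,2-dimethyl-6-prenyl-2H-chromen-5-yl)benzofuran-6-yl pivalate | CC(C)(C)C(=O)Oc1ccc2cc(oc2c1)-c1c(CC=C(C)C)c(O)cc2OC(C)(C)C=Cc12 | intermediate
16 | Cathafuran C (achiral) | CC(C)=CCc1c(O)cc2c(c1-c1cc3ccc(O)cc3o1)C=CC(C)(C)O2 | target

**Total step count:** 12.
**Longest linear sequence:** 9 steps (1→2→3→4→9→10→12→14→15→16 through the convergent fragments; equivalently 5→6→7→8→9→10→12→14→15→16 from resorcinol on the benzofuran branch).

**Three steps most likely to fail**
1. **Step 7 (radical arylation):** Regioselectivity, over-oxidation of the electron-rich arene, MOM loss in AcOH, or incomplete in situ boronate exchange could lower the yield.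
   - Fallback: change to a classical cross-coupling. Lithiate 8 at C2 and brominate it (2-bromo-8), then run a Pd-catalysed Suzuki–Miyaura coupling with 4.
2. **Step 9 (chromene annulation):** Bis-chromene formation or low conversion with the Br-flanked, electron-poor bis-phenol.
   - Fallback: O-alkylate 10 with 3-chloro-3-methylbut-1-yne (K2CO3, CuI, KI), then cyclise the aryl propargyl ether thermally (PhNEt2, 200 °C) via Claisen rearrangement and 6π-electrocyclisation. Use one equivalent so that only one OH reacts.
3. **Step 10 (C-prenylation):** O- versus C-alkylation, and the hindered position flanked by the aryl group.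
   - Fallback: propargylate the phenol with 3-chloro-3-methylbut-1-yne and semi-hydrogenate (Lindlar) to the 1,1-dimethylallyl aryl ether. Then do a [3,3] Claisen rearrangement, which delivers the normal prenyl group at the ortho carbon.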